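**Retrosynthetic overview**

1. The target is cut at the ester O–CH2 bond into tetracontanoic acid and tyrosol. This bond is made last by a Mitsunobu reaction that touches only the aliphatic hydroxyl, and the acid comes from its methyl ester.
2. The strategy rests on the ester carbonyl C1 sitting at the end of an unbranched, unfunctionalised C39 alkyl chain (C2–C40). Methyl tetracontanoate is therefore cut at C1–C2 and C1–OMe into nonatriacont-19-ene, CO and MeOH; a palladium hydride walks to the chain end and carbonylates there, wherever the double bond starts.
3. Nonatriacont-19-ene comes from nonatriacontan-20-ol, this from nonatriacontan-20-one, and the ketone from two molecules of icosanoic acid by ketonic decarboxylation (19 + 1 + 19 carbons; the fortieth carbon arrives as CO).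
4. No ring is formed. The only ring, the para-disubstituted benzene ring of the tyrosol unit, is bought intact.

Key step: step 4

Remark: the target has no stereocentre and no stereogenic double bond, so it is one achiral compound and needs no stereocontrol. The internal alkene is not symmetric in the strict sense (C19=C20 in a 39-carbon chain), but it is the only alkene the symmetric carbinol can give, and it is used as its E/Z mixture together with any positional isomers.

**Route**

Step 1
Reactants: 1 icosanoic acid (2 equiv)
Product: 2 nonatriacontan-20-one
Conditions: MgO (cat.), neat melt, 335–345 °C, N2 stream (–CO2, –H2O)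
Reagents that add atoms: none
Why: Ketonic decarboxylation, in which two carboxylates condense on the basic oxide to a β-keto acid that loses CO2; both halves are identical, so only one ketone can form.

Step 2
Reactants: 2 nonatriacontan-20-one
Product: 3 nonatriacontan-20-ol
Conditions: NaBH4, THF/EtOH, 55–65 °C; then dil. HCl
Reagents that add atoms: none
Why: Borohydride reduction of an unhindered dialkyl ketone, run warm to keep the wax dissolved; the carbinol carbon carries two identical nonadecyl groups, so no stereocentre arises.

Step 3
Reactants: 3 nonatriacontan-20-ol
Product: 4 nonatriacont-19-ene (drawn E; E/Z mixture)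
Conditions: TsOH·H2O (5 mol %), 1,2-dichlorobenzene, reflux, Dean–Stark
Reagents that add atoms: none
Why: Acid-catalysed E1 dehydration driven by azeotropic removal of water; both β-eliminations of the symmetric alcohol give the same alkene, and E/Z or positional scrambling still leaves an unbranched C39 alkene that the next step accepts equally.

Step 4
Reactants: 4 nonatriacont-19-ene; 5 carbon monoxide; 6 methanol
Product: 7 methyl tetracontanoate
Conditions: Pd(OAc)2 (2 mol %), 1,2-bis(di-tert-butylphosphinomethyl)benzene (8 mol %), MeSO3H (20 mol %), CO (20 bar), MeOH/PhMe 1:1, 90 °C; product crystallised on cooling
Reagents that add atoms: none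
Why: Isomerizing alkoxycarbonylation: the cationic diphosphine–palladium hydride inserts the double bond and runs along the chain by reversible β-hydride elimination and re-insertion, so all secondary alkyls and the primary C1 alkyl interconvert faster than any of them is converted to product. CO insertion is also reversible, and the rate-limiting methanolysis is fast only for the unhindered linear acyl inside the pocket of the four tert-butyl groups, which drains the equilibrating pool into the terminal methyl ester and forms the C1–C2 and C1–OMe bonds in one operation. The closest known reaction type is the isomerizing methoxycarbonylation of internal octenes and of methyl oleate or erucate, where the metal travels about eight positions; here it must travel eighteen to nineteen, which lowers the standing share of the terminal alkyl and hence the rate, but not the product-determining discrimination. No ring is closed and no stereocentre is formed. The one selectivity required is linear over branched ester; it is secured by the bulk of the diphosphine and by a chain with no branch, heteroatom or conjugating group at which the walk could stop, and both chain ends give the same ester. The linear C41 ester should crystallise from the cooled mixture and leave branched esters and unreacted alkene in the liquor.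

Step 5
Reactants: 7 methyl tetracontanoate
Product: 8 tetracontanoic acid
Conditions: KOH, EtOH/PhMe/H2O, reflux; then aq. HCl, 70 °C
Reagents that add atoms: potassium hydroxide, [K+].[OH-]
Why: Saponification (acyl–oxygen hydrolysis) of an unhindered methyl ester, run hot with toluene as co-solvent so that the waxy ester stays dissolved, the acid crystallising after acidification.

Step 6
Reactants: 8 tetracontanoic acid; 9 tyrosol (2 equiv)
Product: 10 2-(4-hydroxyphenyl)ethyl tetracontanoate
Conditions: PPh3 (1.05 equiv), DIAD (1.05 equiv, slow addition), THF/PhMe, 50 °C
Reagents that add atoms: none
Why: Mitsunobu esterification, in which the carboxylic acid, far more acidic than the phenol, protonates the betaine and its carboxylate displaces the phosphorus-activated primary aliphatic oxygen of tyrosol; this chemoselectivity is known for phenolic alcohols, so the phenol should stay free.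

**Compound list**

1 | icosanoic (arachidic) acid | CCCCCCCCCCCCCCCCCCCC(=O)O | starting material
2 | nonatriacontan-20-one | CCCCCCCCCCCCCCCCCCCC(=O)CCCCCCCCCCCCCCCCCCC | intermediate
3 | nonatriacontan-20-ol | CCCCCCCCCCCCCCCCCCCC(O)CCCCCCCCCCCCCCCCCCC | intermediate
4 | nonatriacont-19-ene (drawn E; E/Z mixture used) | CCCCCCCCCCCCCCCCCC/C=C/CCCCCCCCCCCCCCCCCCC | intermediate
5 | carbon monoxide | [C-]#[O+] | starting material
6 | methanol | CO | starting material
7 | methyl tetracontanoate | CCCCCCCCCCCCCCCCCCCCCCCCCCCCCCCCCCCCCCCC(=O)OC | intermediate
8 | tetracontanoic acid | CCCCCCCCCCCCCCCCCCCCCCCCCCCCCCCCCCCCCCCC(=O)O | intermediate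
9 | tyrosol, 2-(4-hydroxyphenyl)ethanol | OCCc1ccc(O)cc1 | starting material
10 | 2-(4-hydroxyphenyl)ethyl tetracontanoate | CCCCCCCCCCCCCCCCCCCCCCCCCCCCCCCCCCCCCCCC(=O)OCCc1ccc(O)cc1 | target

Total step count: 6
Longest linear sequence: 6 steps (1 to 10)

**Steps most likely to fail**

Step 4. The walk may stall in a poorly solvated wax, or carbonylation of internal alkyls may begin to compete over so long a distance; conversion would then stay low or branched esters would contaminate the product. The fallback sets out from 4 and comes back at 7. It replaces the catalytic kinetic funnel by a base-mediated isomerisation that is held at the chain end as an acetylide. Bromine in CH2Cl2 at 0 °C should add to the double bond and give 19,20-dibromononatriacontane F1 as a diastereomer mixture. Double dehydrobromination with KOtBu and catalytic 18-crown-6 in refluxing petroleum ether should give nonatriacont-19-yne F2. Potassium 3-aminopropylamide in 1,3-diaminopropane with THF as co-solvent (alkyne zipper) should move the triple bond to the terminus and, after aqueous quench, give nonatriacont-1-yne F3; positional isomers carried over from the dehydration converge on the same alkyne. Lithiation with n-BuLi in THF and trapping with methyl chloroformate should give methyl tetracont-2-ynoate F4, and hydrogenation over Pd/C in warm toluene/EtOAc should return to 7.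

Step 6. Once the sparingly soluble acid precipitates or is used up, the phenol can take over as the acidic partner, and aryl ether formation (oligomerisation of tyrosol, O-alkylation of the product) would then compete. The fallback sets out from 8 and comes back at 10. It activates the acid instead of the alcohol and masks the phenol. Oxalyl chloride with catalytic DMF in warm toluene should give tetracontanoyl chloride F5. Acylation of commercial 2-[4-(benzyloxy)phenyl]ethanol (OCCc1ccc(OCc2ccccc2)cc1) with pyridine and catalytic DMAP in toluene should give 2-[4-(benzyloxy)phenyl]ethyl tetracontanoate F6. Hydrogenolysis of the benzyl ether over Pd/C in warm THF/EtOAc should then free the phenol and give 10; the homobenzylic ester is not cleaved under these conditions.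

Step 3. Ionisation of the unactivated secondary carbinol may be slow, and the cation may be diverted into ether formation or alkylation of the solvent instead of losing a proton. The fallback sets out from 3 and comes back at 4. It avoids the carbocation by a base-induced E2 elimination. Methanesulfonyl chloride and Et3N in warm THF/CH2Cl2 should give nonatriacontan-20-yl methanesulfonate F7, and KOtBu in THF/DMSO at 60 °C should eliminate methanesulfonate to give 4.

**Further compounds**

F1 | step 4 | 19,20-dibromononatriacontane (diastereomer mixture) | CCCCCCCCCCCCCCCCCCC(Br)C(Br)CCCCCCCCCCCCCCCCCCC
F2 | step 4 | nonatriacont-19-yne | CCCCCCCCCCCCCCCCCCC#CCCCCCCCCCCCCCCCCCCC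
F3 | step 4 | nonatriacont-1-yne | C#CCCCCCCCCCCCCCCCCCCCCCCCCCCCCCCCCCCCCCC
F4 | step 4 | methyl tetracont-2-ynoate | CCCCCCCCCCCCCCCCCCCCCCCCCCCCCCCCCCCCCC#CC(=O)OC
F5 | step 6 | tetracontanoyl chloride | CCCCCCCCCCCCCCCCCCCCCCCCCCCCCCCCCCCCCCCC(=O)Cl
F6 | step 6 | 2-[4-(benzyloxy)phenyl]ethyl tetracontanoate | CCCCCCCCCCCCCCCCCCCCCCCCCCCCCCCCCCCCCCCC(=O)OCCc1ccc(OCc2ccccc2)cc1
F7 | step 3 | nonatriacontan-20-yl methanesulfonate | CCCCCCCCCCCCCCCCCCCC(OS(C)(=O)=O)CCCCCCCCCCCCCCCCCCC
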